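Ring B, the 7-oxabicyclo[2.2.1]heptane, is read as an intramolecular [3+2] adduct of a ketone (C4=O7) and the three-carbon unit C5–C6–C1. In acyclic β-bromo ketone 13 the terminal vinyl carbon adds to the activated carbonyl (C4–C5), the cation at C6 is relayed to C1 by a 1,2-hydride shift, the C2 bromine bridges it, and the new hydroxyl opens this bromonium (O7–C1). One operation thus closes the carbocycle and the oxygen bridge and sets both bridgeheads from the C2–Br stereocentre; it exploits the 1,4-relationship of C4 and C1 and the anti O7/Br arrangement. Ketone 13 arises from a chromium-mediated fragment coupling and an enantiospecific bromonium cyclisation with semipinacol shift that builds ring A.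

Key step: step 10

Remark: locants C1–C6 and O7 are those of the oxabicycle of 14 (C1 methyl-bearing bridgehead, C2 CHBr, C3 CH2, C4 bridgehead on ring A, C5–C6 the CH2CH2 bridge); in 13 they correspond to hexenone C4, C3, C2, C1, C6, C5 and the carbonyl oxygen. Compounds 1, 6, 7 and the fructose-derived ketone catalyst are taken as purchasable.

Step 1
Reactants: 1 6-methylhept-5-en-2-one
Product: 3 6-methylhepta-1,5-dien-2-yl trifluoromethanesulfonate, via lithium enolate 2 (not isolated)
Conditions: LiN(iPr)2, THF, −78 °C; then PhNTf2, −78 °C to 0 °C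
Reagents that add atoms: N-phenylbis(trifluoromethanesulfonimide), FC(F)(F)S(=O)(=O)N(c1ccccc1)S(=O)(=O)C(F)(F)F
Why: Kinetic deprotonation by the hindered amide removes a methyl proton and O-sulfonylation of the terminal enolate gives the 2-substituted enol triflate (enol triflate formation), with no stereocentre formed.

Step 2
Reactants: 3 6-methylhepta-1,5-dien-2-yl trifluoromethanesulfonate
Product: 4 4-[(2R)-3,3-dimethyloxiran-2-yl]but-1-en-2-yl trifluoromethanesulfonate
Conditions: D-fructose-derived Shi ketone (30 mol %), KHSO5 (Oxone triple salt), K2CO3, Bu4NHSO4, aq. Na2B4O7/Na2EDTA, MeCN/CH2(OMe)2, 0 °C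
Reagents that add atoms: potassium peroxymonosulfate, [K+].[O-]S(=O)(=O)OO
Why: The chiral dioxirane reacts only with the electron-rich trisubstituted alkene (the enol triflate is electron-poor) through a spiro transition state, and the D-fructose-derived ketone should deliver the (R)-epoxide (Shi asymmetric epoxidation).

Step 3
Reactants: 4 4-[(2R)-3,3-dimethyloxiran-2-yl]but-1-en-2-yl trifluoromethanesulfonate
Product: 5 (5S)-5-bromo-6-hydroxy-6-methylhept-1-en-2-yl trifluoromethanesulfonate
Conditions: Li2NiBr4, THF, 0 °C to rt; aqueous work-up
Reagents that add atoms: dilithium tetrabromonickelate, [Li+].[Li+].[Ni+2].[Br-].[Br-].[Br-].[Br-]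
Why: Soft bromide opens the epoxide by SN2 attack at the less substituted carbon with inversion, giving the (S)-bromide and the tertiary alcohol under neutral conditions that leave the enol triflate untouched (regioselective epoxide ring opening).

Step 4
Reactants: 6 3-[(tert-butyldimethylsilyl)oxy]propan-1-ol; 7 but-3-en-2-yl acetate
Product: 8 (3S,4R)-1-[(tert-butyldimethylsilyl)oxy]-4-methylhex-5-en-3-ol
Conditions: [Ir(cod)Cl]2 (2.5 mol %), (R)-SEGPHOS (5 mol %), 4-cyano-3-nitrobenzoic acid (10 mol %), Cs2CO3 (20 mol %), THF, 90 °C
Reagents that add atoms: none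
Why: The iridium catalyst dehydrogenates the alcohol to the aldehyde and turns 7 into an (E)-σ-crotyl complex that adds through a closed chair transition state, which gives the anti adduct, while (R)-SEGPHOS is assigned to Re-face attack and so sets 3S,4R (iridium-catalysed transfer-hydrogenative carbonyl crotylation).

Step 5
Reactants: 8 (3S,4R)-1-[(tert-butyldimethylsilyl)oxy]-4-methylhex-5-en-3-ol
Product: 9 {[(3R,4R)-3-bromo-4-methylhex-5-en-1-yl]oxy}(tert-butyl)dimethylsilane
Conditions: PPh3, CBr4, CH2Cl2, 0 °C to rt
Reagents that add atoms: carbon tetrabromide, BrC(Br)(Br)Br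
Why: The alkoxyphosphonium salt is displaced by bromide in an SN2 step with inversion, turning the 3S alcohol into the 3R bromide while C4 is untouched (Appel reaction).

Step 6
Reactants: 9 {[(3R,4R)-3-bromo-4-methylhex-5-en-1-yl]oxy}(tert-butyl)dimethylsilane
Product: 10 (3R,4R)-3-bromo-4-methylhex-5-en-1-ol
Conditions: HF·pyridine, THF, 0 °C to rt
Reagents that add atoms: none
Why: Fluoride cleaves the primary silyl ether under mildly acidic conditions, so the γ-bromo alcohol never meets a base that could close an oxetane or eliminate HBr (silyl ether cleavage).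

Step 7
Reactants: 10 (3R,4R)-3-bromo-4-methylhex-5-en-1-ol
Product: 11 (3R,4R)-3-bromo-4-methylhex-5-enal
Conditions: Dess–Martin periodinane, CH2Cl2, 0 °C; used at once
Reagents that add atoms: none
Why: The periodinane oxidises the primary alcohol to the aldehyde under non-basic conditions at 0 °C, which should avoid E1cB loss of HBr from the β-bromo aldehyde (Dess–Martin oxidation).

Step 8
Reactants: 5 (5S)-5-bromo-6-hydroxy-6-methylhept-1-en-2-yl trifluoromethanesulfonate; 11 (3R,4R)-3-bromo-4-methylhex-5-enal
Product: 12 (3R,4R,10S)-4,10-dibromo-3,11-dimethyl-7-methylidenedodec-1-ene-6,11-diol (both epimers at the C6 carbinol)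
Conditions: CrCl2 (4 equiv), NiCl2 (2 mol %), DMF, 0 °C to rt
Reagents that add atoms: none
Why: Zerovalent nickel inserts into the C–OTf bond, the alkenyl group passes to chromium and the trivalent alkenylchromium adds only to the aldehyde in a neutral medium that tolerates both alkyl bromides and the free tertiary alcohol; the new carbinol forms as both epimers, which does not matter because it becomes the ketone carbon in step 9 (Nozaki–Hiyama–Kishi coupling).

Step 9
Reactants: 12 (3R,4R,10S)-4,10-dibromo-3,11-dimethyl-7-methylidenedodec-1-ene-6,11-diol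
Product: 13 (3R,4R)-3-bromo-1-[(1S,4S)-4-bromo-3,3-dimethylcyclohexyl]-4-methylhex-5-en-1-one
Conditions: TfOH (5 mol %), HFIP/CH2Cl2 (1:4), −20 °C to 0 °C
Reagents that add atoms: none
Why: Acid ionises the tertiary alcohol with anchimeric help from the vicinal bromine to a configurationally defined bromonium ion, the 1,1-disubstituted alkene attacks its tertiary carbon through a chair (6-endo) so that the C–Br configuration is retained and bromine ends equatorial, the tertiary cation next to the carbinol is discharged by a 1,2-hydride shift to the ketone, and the ring carbon α to the carbonyl equilibrates under the acid to the equatorial, 1,4-trans arrangement (bromonium-induced cation–olefin cyclisation terminated by a semipinacol shift).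

Step 10
Reactants: 13 (3R,4R)-3-bromo-1-[(1S,4S)-4-bromo-3,3-dimethylcyclohexyl]-4-methylhex-5-en-1-one
Product: 14 (1R,2R,4S)-2-bromo-4-[(1S,4S)-4-bromo-3,3-dimethylcyclohexyl]-1-methyl-7-oxabicyclo[2.2.1]heptane
Conditions: HNTf2 (20 mol %), HFIP/CH2Cl2 (1:4), −20 °C to rt
Reagents that add atoms: none
Why: Proposed new method: the protonated ketone is attacked by the terminal vinyl carbon (Prins addition), the secondary cation at C6 is relayed to C1 by a 1,2-hydride shift, the C2 bromine bridges the tertiary cation, and the tertiary hydroxyl opens this bromonium ion at C1, so that 13 isomerises to 14 with no atom gained or lost. The closest known reaction types are the acid-induced Prins or carbonyl-ene cyclisation of unsaturated ketones, whose zwitterions undergo 1,2-hydride shifts, and the acid-catalysed closure of terpinen-4-ol to 1,4-cineole together with transannular bromoetherification; the combination on a β-bromo ketone has not been shown. The carbocycle (C1 to C6) closes by 6-endo-trig attack at the alkene (6-exo-trig at the carbonyl), and the oxygen bridge closes by transannular attack of O7 on C1, a 5-exo-tet opening of the bromonium ion seen from the C5–C6 bridge. C4 is set in the Prins step by a chair transition state with ring A and the C2 bromine equatorial and the C1 hydrogen axial, which places the carbinol oxygen axial and trans to bromine; C1 is then set by the bridge, since O7 can reach C1 only on its own face, anti to bromine, which gives the endo bromide. The step needs Markovnikov attack at the terminal carbon, secured by the monosubstituted alkene, and the O/Br trans relationship, secured by the chair and by proof-reading, because the Prins addition is reversible and only the trans isomer can close. It also needs the β-bromo ketone to survive, which catalytic acid at low temperature in non-nucleophilic HFIP should secure.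

Compound list
1 | 6-methylhept-5-en-2-one | CC(=O)CCC=C(C)C | starting material
2 | lithium 6-methylhepta-1,5-dien-2-olate | [Li]OC(=C)CCC=C(C)C | intermediate
3 | 6-methylhepta-1,5-dien-2-yl trifluoromethanesulfonate | C=C(OS(=O)(=O)C(F)(F)F)CCC=C(C)C | intermediate
4 | 4-[(2R)-3,3-dimethyloxiran-2-yl]but-1-en-2-yl trifluoromethanesulfonate | C=C(OS(=O)(=O)C(F)(F)F)CC[C@H]1OC1(C)C | intermediate
5 | (5S)-5-bromo-6-hydroxy-6-methylhept-1-en-2-yl trifluoromethanesulfonate | C=C(OS(=O)(=O)C(F)(F)F)CC[C@H](Br)C(C)(C)O | intermediate
6 | 3-[(tert-butyldimethylsilyl)oxy]propan-1-ol | OCCCO[Si](C)(C)C(C)(C)C | starting material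
7 | but-3-en-2-yl acetate (racemic) | CC(OC(C)=O)C=C | starting material
8 | (3S,4R)-1-[(tert-butyldimethylsilyl)oxy]-4-methylhex-5-en-3-ol | C=C[C@@H](C)[C@@H](O)CCO[Si](C)(C)C(C)(C)C | intermediate
9 | {[(3R,4R)-3-bromo-4-methylhex-5-en-1-yl]oxy}(tert-butyl)dimethylsilane | C=C[C@@H](C)[C@H](Br)CCO[Si](C)(C)C(C)(C)C | intermediate
10 | (3R,4R)-3-bromo-4-methylhex-5-en-1-ol | C=C[C@@H](C)[C@H](Br)CCO | intermediate
11 | (3R,4R)-3-bromo-4-methylhex-5-enal | C=C[C@@H](C)[C@H](Br)CC=O | intermediate
12 | (3R,4R,10S)-4,10-dibromo-3,11-dimethyl-7-methylidenedodec-1-ene-6,11-diol, both epimers at C6 | C=C[C@@H](C)[C@H](Br)CC(O)C(=C)CC[C@H](Br)C(C)(C)O | intermediate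
13 | (3R,4R)-3-bromo-1-[(1S,4S)-4-bromo-3,3-dimethylcyclohexyl]-4-methylhex-5-en-1-one | C=C[C@@H](C)[C@H](Br)CC(=O)[C@H]1CC[C@H](Br)C(C)(C)C1 | intermediate
14 | (1R,2R,4S)-2-bromo-4-[(1S,4S)-4-bromo-3,3-dimethylcyclohexyl]-1-methyl-7-oxabicyclo[2.2.1]heptane | CC1(C)C[C@@H]([C@@]23CC[C@@](C)(O2)[C@H](Br)C3)CC[C@@H]1Br | target

Total step count: 10. Longest linear sequence: 7 steps (steps 4 to 10, from 6).

Steps most likely to fail

Step 10 (Proposed new method). The vinyl group may be too weak a nucleophile, so that acid-induced loss of HBr from the β-bromo ketone or protonation of the alkene outruns the Prins addition, or the addition may give the O/Br cis arrangement. The fallback uses known chemistry, sets out from 5 and comes back at 14. Commercial 4-methylpent-4-en-1-ol is oxidised with Dess–Martin periodinane to 4-methylpent-4-enal F1. CrCl2/NiCl2 coupling of 5 with F1 gives the allylic diol F2, and the ionisation, cyclisation and hydride shift of step 9 turn it into the ring A ketone F3. BINOL-catalysed asymmetric allylboration with allyldiisopropoxyborane, using the 3,3'-dibromo-BINOL antipode that delivers the (4S)-carbinol, sets C4 by reagent control in the tertiary homoallylic alcohol F4. Ring-closing metathesis with the second-generation Grubbs catalyst closes the carbocycle as the cyclohexenol F5. NBS in CH2Cl2 at 0 °C then effects transannular bromoetherification: the hydroxyl attacks C1 anti to the bromonium ion, which forms the O7–C1 bond and the endo C2–Br bond and gives 14.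

Step 9. Capture of the bromonium ion or of the tertiary cation by the free allylic hydroxyl, or proton loss from the tertiary cation, may compete with the hydride shift. The fallback sets out from 12 and comes back at 13. The secondary allylic alcohol is silylated selectively (Et3SiCl, imidazole, CH2Cl2; the tertiary alcohol is left) to give the triethylsilyl ether F6. Ionisation in HFIP then runs as a silyloxy-driven semipinacol shift: the oxygen can no longer act as a nucleophile, and the β-silyloxy cation is discharged by the hydride shift with loss of the silyl group to give 13.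

Step 8. β-Elimination of HBr from aldehyde 11 during the slow chromium-mediated coupling would destroy the C2–Br stereocentre. The fallback sets out from 10 and 5 and comes back at 12. Alcohol 10 is oxidised (TEMPO, PhI(OAc)2, MeCN/H2O) to the bromo acid F7, which 1-chloro-N,N,2-trimethylprop-1-en-1-amine converts under neutral conditions into the acid chloride F8, a species that does not enolise readily. Triflate 5 is stannylated (Pd(PPh3)4, Me3SnSnMe3, LiCl, THF) to the vinylstannane F9. Stille acylation of F9 with F8 (Pd2(dba)3, tri(2-furyl)phosphine) gives the enone F10, and Luche reduction (NaBH4, CeCl3·7H2O, MeOH, −78 °C) returns 12.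

Further compounds
F1 | step 10 | 4-methylpent-4-enal | C=C(C)CCC=O
F2 | step 10 | (9S)-9-bromo-2,10-dimethyl-6-methylideneundec-1-ene-5,10-diol, both epimers at C5 | C=C(C)CCC(O)C(=C)CC[C@H](Br)C(C)(C)O
F3 | step 10 | 1-[(1S,4S)-4-bromo-3,3-dimethylcyclohexyl]-4-methylpent-4-en-1-one | C=C(C)CCC(=O)[C@H]1CC[C@H](Br)C(C)(C)C1
F4 | step 10 | (4S)-4-[(1S,4S)-4-bromo-3,3-dimethylcyclohexyl]-7-methylocta-1,7-dien-4-ol | C=C(C)CC[C@](O)(CC=C)[C@H]1CC[C@H](Br)C(C)(C)C1
F5 | step 10 | (1S)-1-[(1S,4S)-4-bromo-3,3-dimethylcyclohexyl]-4-methylcyclohex-3-en-1-ol | CC1=CC[C@](O)([C@H]2CC[C@H](Br)C(C)(C)C2)CC1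
F6 | step 9 | (3R,4R,10S)-4,10-dibromo-3,11-dimethyl-7-methylidene-6-[(triethylsilyl)oxy]dodec-1-en-11-ol, both epimers at C6 | C=C[C@@H](C)[C@H](Br)CC(O[Si](CC)(CC)CC)C(=C)CC[C@H](Br)C(C)(C)O
F7 | step 8 | (3R,4R)-3-bromo-4-methylhex-5-enoic acid | C=C[C@@H](C)[C@H](Br)CC(=O)O
F8 | step 8 | (3R,4R)-3-bromo-4-methylhex-5-enoyl chloride | C=C[C@@H](C)[C@H](Br)CC(=O)Cl
F9 | step 8 | (3S)-3-bromo-2-methyl-6-(trimethylstannyl)hept-6-en-2-ol | C=C([Sn](C)(C)C)CC[C@H](Br)C(C)(C)O
F10 | step 8 | (3R,4R,10S)-4,10-dibromo-11-hydroxy-3,11-dimethyl-7-methylidenedodec-1-en-6-one | C=C[C@@H](C)[C@H](Br)CC(=O)C(=C)CC[C@H](Br)C(C)(C)O
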